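## Retrosynthetic overview

1. Target 11 ⇒ aryl iodide 9 + acrylic acid (Heck, last step); 9 ⇒ iodo alcohol 7 + p-coumaric acid (Mitsunobu ester bond).
2. 7 ⇒ alcohol 5 by iodination para to the ring oxygen.
3. 5 ⇒ open-chain phenol–enal 3. Presumed biosynthesis: the prenyl side chain of a prenylated p-coumarate is oxidised at its (E)-methyl group to the enal, and the phenol oxygen adds to it in conjugate fashion. The same closure is used here; it sets both stereocentres in one operation, and the aldehyde is reduced in the same flask.
4. 3 ⇒ 2-allylphenol + methacrolein (cross-metathesis gives the oxidised prenyl unit directly).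
5. Ring order: both benzene rings are bought; the dihydrofuran ring is the only ring formed (step 2).

Assumption: 9-amino-9-deoxy-epi-quinine is taken to deliver the (2S) ring carbon; if the first run shows the opposite sense, the pseudoenantiomeric amine made from quinidine is used and nothing else changes.

## Route

Step 1
Reactants: 1 2-allylphenol; 2 methacrolein
Product: 3 (2E)-4-(2-hydroxyphenyl)-2-methylbut-2-enal
Conditions: methacrolein (5 equiv), second-generation Hoveyda–Grubbs catalyst RuCl2(=CH-C6H4-2-OiPr)(1,3-dimesitylimidazolidin-2-ylidene) (3 mol%), CH2Cl2, 40 °C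
Reagents that add atoms: methacrolein (2), CC(=C)C=O
Why: Olefin cross-metathesis of a terminal alkene with the electron-poor 1,1-disubstituted methacrolein favours the cross product and gives the trisubstituted (E)-enal under thermodynamic control, the free phenol is tolerated by the ruthenium carbene, and no stereocentre is formed.

Step 2
Reactants: 3 (2E)-4-(2-hydroxyphenyl)-2-methylbut-2-enal
Product: 5 (2S)-2-[(2S)-2,3-dihydro-1-benzofuran-2-yl]propan-1-ol, via (2R)-2-[(2S)-2,3-dihydro-1-benzofuran-2-yl]propanal 4 (not isolated)
Conditions: 9-amino-9-deoxy-epi-quinine (20 mol%), TFA (30 mol%), toluene, 0 °C to rt; then short SiO2 plug, NaBH4, MeOH, −20 °C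
Reagents that add atoms: none
Why: Proposed new method: the cinchona primary amine condenses with the α-branched enal to an iminium ion, its quinuclidine nitrogen takes the phenol proton and steers a 5-exo-trig oxa-Michael attack onto one face of the β-carbon (sets the ring carbon as S), and the resulting enamine is protonated at the α-carbon under catalyst control on the face anti to the new C–O bond (sets the methyl-bearing carbon, R in aldehyde 4 and S in alcohol 5), after which hydrolysis and immediate NaBH4 reduction stop retro-Michael and α-epimerisation; the closest known reaction types are primary-amine iminium conjugate addition/protonation cascades of α-branched enals with thiols, indoles and hydrogen peroxide, and amine- or squaramide-catalysed intramolecular phenol oxa-Michael closures of enones to 2-substituted dihydrobenzofurans; high ee at the ring carbon is expected, the dr at the α-carbon is the uncertain element, and the minor diastereomer is removed by chromatography at 5.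

Step 3
Reactants: 5 (2S)-2-[(2S)-2,3-dihydro-1-benzofuran-2-yl]propan-1-ol; 6 N-iodosuccinimide
Product: 7 (2S)-2-[(2S)-5-iodo-2,3-dihydro-1-benzofuran-2-yl]propan-1-ol
Conditions: NIS (1.05 equiv), TFA (20 mol%), MeCN, 0 °C to rt
Reagents that add atoms: N-iodosuccinimide (6), O=C1CCC(=O)N1I
Why: Electrophilic aromatic iodination of a 2,3-dihydrobenzofuran goes para to the ring oxygen (C5), and the primary alcohol and both stereocentres are untouched.

Step 4
Reactants: 7 (2S)-2-[(2S)-5-iodo-2,3-dihydro-1-benzofuran-2-yl]propan-1-ol; 8 p-coumaric acid [(2E)-3-(4-hydroxyphenyl)prop-2-enoic acid]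
Product: 9 (2S)-2-[(2S)-5-iodo-2,3-dihydro-1-benzofuran-2-yl]propyl (2E)-3-(4-hydroxyphenyl)prop-2-enoate
Conditions: p-coumaric acid (1.3 equiv), PPh3, DIAD, THF, 0 °C to rt
Reagents that add atoms: p-coumaric acid (8), OC(=O)/C=C/c1ccc(O)cc1
Why: Mitsunobu esterification, in which the alkoxyphosphonium ion of the primary alcohol is displaced by the carboxylate; the carboxylic acid is about five pKa units more acidic than the phenol, so the phenol needs no protection, and the reacting carbon is a CH2, so no stereocentre is affected.

Step 5
Reactants: 9 (2S)-2-[(2S)-5-iodo-2,3-dihydro-1-benzofuran-2-yl]propyl (2E)-3-(4-hydroxyphenyl)prop-2-enoate; 10 acrylic acid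
Product: 11 (2E)-3-[(2S)-2-{(2S)-1-[(2E)-3-(4-hydroxyphenyl)prop-2-enoyl]oxypropan-2-yl}-2,3-dihydro-1-benzofuran-5-yl]prop-2-enoic acid (target)
Conditions: acrylic acid (3 equiv), Pd(OAc)2 (5 mol%), Bu4NCl, NaHCO3, DMF, 70 °C; then 1 M HCl
Reagents that add atoms: acrylic acid (10), C=CC(=O)O
Why: Mizoroki–Heck reaction, in which oxidative addition of the aryl iodide to zerovalent palladium, insertion of the unhindered acrylate and syn β-hydride elimination give the (E)-cinnamic acid directly; the 1,2-disubstituted coumarate alkene inserts far more slowly than acrylic acid, and bicarbonate at 70 °C does not cleave the ester.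

## Compound list

1 | 2-allylphenol [2-(prop-2-en-1-yl)phenol] | C=CCc1ccccc1O | starting material
2 | methacrolein (2-methylprop-2-enal) | CC(=C)C=O | starting material
3 | (2E)-4-(2-hydroxyphenyl)-2-methylbut-2-enal | O=C/C(C)=C/Cc1ccccc1O | intermediate
4 | (2R)-2-[(2S)-2,3-dihydro-1-benzofuran-2-yl]propanal | C[C@@H](C=O)[C@@H]1Cc2ccccc2O1 | intermediate
5 | (2S)-2-[(2S)-2,3-dihydro-1-benzofuran-2-yl]propan-1-ol | C[C@@H](CO)[C@@H]1Cc2ccccc2O1 | intermediate
6 | N-iodosuccinimide | O=C1CCC(=O)N1I | starting material
7 | (2S)-2-[(2S)-5-iodo-2,3-dihydro-1-benzofuran-2-yl]propan-1-ol | C[C@@H](CO)[C@@H]1Cc2cc(I)ccc2O1 | intermediate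
8 | p-coumaric acid [(2E)-3-(4-hydroxyphenyl)prop-2-enoic acid] | OC(=O)/C=C/c1ccc(O)cc1 | starting material
9 | (2S)-2-[(2S)-5-iodo-2,3-dihydro-1-benzofuran-2-yl]propyl (2E)-3-(4-hydroxyphenyl)prop-2-enoate | C[C@@H](COC(=O)/C=C/c1ccc(O)cc1)[C@@H]1Cc2cc(I)ccc2O1 | intermediate
10 | acrylic acid (prop-2-enoic acid) | C=CC(=O)O | starting material
11 | (2E)-3-[(2S)-2-{(2S)-1-[(2E)-3-(4-hydroxyphenyl)prop-2-enoyl]oxypropan-2-yl}-2,3-dihydro-1-benzofuran-5-yl]prop-2-enoic acid | C[C@@H](COC(=O)/C=C/c1ccc(O)cc1)[C@@H]1Cc2cc(/C=C/C(=O)O)ccc2O1 | target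

## Step count and risks

Total steps: 5. Longest linear sequence: 5 (1 → 3 → 5 → 7 → 9 → 11).

**Step 2 (most likely to fail).** The ee at the ring carbon and especially the dr at the methyl-bearing carbon are not secured by precedent, and the aldehyde can epimerise or revert before reduction. The fallback sets out from 3 and comes back at 5; it closes the ring by allylic substitution and sets the second centre in a separate step.
- Luche reduction of 3 (NaBH4, CeCl3·7H2O, MeOH, 0 °C) gives (2E)-4-(2-hydroxyphenyl)-2-methylbut-2-en-1-ol F1.
- Methyl chloroformate and pyridine convert both hydroxyl groups into carbonates, giving methyl (2E)-4-{2-[(methoxycarbonyl)oxy]phenyl}-2-methylbut-2-en-1-yl carbonate F2.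
- Pd2(dba)3·CHCl3 with the DACH-phenyl Trost ligand (the enantiomer that proves to give the S product) ionises the allylic carbonate to a π-allyl complex of divalent palladium. The methoxide released frees the phenoxide from the aryl carbonate, and 5-exo O-allylation gives (2S)-2-(prop-1-en-2-yl)-2,3-dihydro-1-benzofuran F3.
- Hydroboration of F3 with catecholborane catalysed by RhCl(PPh3)3, then NaOH/H2O2, gives 5. The catalysed reaction is syn-selective for 1,1-disubstituted alkenes bearing an allylic oxygen, and syn is the relationship the target needs.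

**Step 1.** The cross-metathesis may stall, isomerise the allyl group, or give an enal that cyclises racemically on isolation. The fallback sets out from 1 and comes back at 3, replacing metathesis by olefination.
- Ozonolysis of 1 (O3, CH2Cl2/MeOH, −78 °C; Me2S) gives (2-hydroxyphenyl)acetaldehyde in its closed lactol form, 2,3-dihydro-1-benzofuran-2-ol F4.
- Wittig reaction of F4 with the stabilised ylide 2-(triphenylphosphoranylidene)propanal (toluene, 90 °C) opens the lactol and gives the (E)-enal 3.

**Step 4.** The unprotected phenol of p-coumaric acid may compete in the Mitsunobu reaction, or yields may be low. The fallback sets out from 7 and comes back at 9, building the cinnamate on the alcohol instead of coupling it.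
- Heating 7 with Meldrum's acid (toluene, 110 °C) gives the malonic half-ester 3-{(2S)-2-[(2S)-5-iodo-2,3-dihydro-1-benzofuran-2-yl]propoxy}-3-oxopropanoic acid F5.
- Knoevenagel–Doebner condensation of F5 with 4-hydroxybenzaldehyde (pyridine, catalytic piperidine, 60 °C) with decarboxylation gives the (E)-coumarate 9 without phenol protection.

## Further compounds

F1 | step 2 | (2E)-4-(2-hydroxyphenyl)-2-methylbut-2-en-1-ol | OC/C(C)=C/Cc1ccccc1O
F2 | step 2 | methyl (2E)-4-{2-[(methoxycarbonyl)oxy]phenyl}-2-methylbut-2-en-1-yl carbonate | COC(=O)OC/C(C)=C/Cc1ccccc1OC(=O)OC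
F3 | step 2 | (2S)-2-(prop-1-en-2-yl)-2,3-dihydro-1-benzofuran | CC(=C)[C@@H]1Cc2ccccc2O1
F4 | step 1 | 2,3-dihydro-1-benzofuran-2-ol | OC1Cc2ccccc2O1
F5 | step 4 | 3-{(2S)-2-[(2S)-5-iodo-2,3-dihydro-1-benzofuran-2-yl]propoxy}-3-oxopropanoic acid | C[C@@H](COC(=O)CC(=O)O)[C@@H]1Cc2cc(I)ccc2O1
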